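In flavanone numbering (double primes for the 4-hydroxyphenyl half), C4=O and C4''=O stand 1,4 to each other across C3–C3'', and C4'' is held by ring A of unit 2 and O1'' next to C2''. The route therefore rests on cutting C4''–C3'': an intramolecular Stetter reaction makes the formyl carbon of a salicylaldehyde ether an acyl anion equivalent, forms that bond, closes ring C of unit 2 and sets C3'' trans to the C2'' aryl group, leaving a C3 methylene for an aldol and Mitsunobu closure of unit 1. The precursor is an (R)-configured γ-(2-formylaryloxy) E-enone whose ketone-side phenol is a silyl ether, so that no acid is needed later.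

Key step: step 8

Remark: unit 1 is the 4-methoxyphenyl flavanone (unprimed), unit 2 the 4-hydroxyphenyl flavanone (double-primed); the target is (2S,3R,2''R,3''S), trans in both pyranone rings.

Assumption: (+)-MIB acts in the sense of its usual model (it sends vinyl to the Re face of the aldehyde); if a model run shows the opposite sense, its antipode is used. The enantiomer of the triazolium salt that is matched with C2'' (R) and the enantiomer of Ipc2BOTf that sends the enolate to the Re face of the aldehyde are each fixed in a model run.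

Step 1
Reactants: 1 4-(benzyloxy)benzaldehyde
Product: 2 (1R)-1-[4-(benzyloxy)phenyl]prop-2-en-1-ol
Conditions: CH2=CHMgBr (2.4 equiv), ZnCl2 (1.2 equiv), THF/toluene, 0 °C, then 1,4-dioxane, filter; (+)-MIB [(2R)-3-exo-morpholinoisoborneol] (5 mol %), 1, toluene, −20 to 0 °C; aq NH4Cl
Reagents that add atoms: divinylzinc, C=C[Zn]C=C, made in the flask from vinylmagnesium bromide, C=C[Mg]Br
Why: Amino-alcohol-catalysed addition of a vinylzinc reagent to an aryl aldehyde, in which the chiral zinc aminoalkoxide should deliver the vinyl group to the Re face of the formyl group and so set the carbinol carbon (later C2'') as R, the magnesium salts being removed as their dioxane complex so that no uncatalysed addition lowers the selectivity.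

Step 2
Reactants: 3 2,4,6-trifluorobenzaldehyde
Product: 4 2,4-bis(benzyloxy)-6-fluorobenzaldehyde
Conditions: BnOH (2.0 equiv), NaH (2.0 equiv), THF, −20 °C to rt
Reagents that add atoms: benzyl alcohol, OCc1ccccc1
Why: Twofold SNAr through formyl-stabilised Meisenheimer complexes, in which para-then-ortho and ortho-then-para displacement converge on the same 2,4-pattern and the third fluorine, now on an electron-richer ring, should react too slowly to be lost with two equivalents of alkoxide.

Step 3
Reactants: 2 (1R)-1-[4-(benzyloxy)phenyl]prop-2-en-1-ol, 4 2,4-bis(benzyloxy)-6-fluorobenzaldehyde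
Product: 5 2,4-bis(benzyloxy)-6-{[(1R)-1-[4-(benzyloxy)phenyl]prop-2-en-1-yl]oxy}benzaldehyde
Conditions: 2, KN(SiMe3)2 (1.0 equiv), THF, −78 °C; then 4, THF/DMF, −40 °C to rt
Reagents that add atoms: none
Why: SNAr of the potassium alkoxide at the fluorine ortho to the formyl group, which leaves the carbinol C–O bond intact so that the R configuration is carried over unchanged, while one equivalent of base at low temperature should keep the allylic alkoxide from isomerising.

Step 4
Reactants: 6 2',4',6'-trihydroxyacetophenone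
Product: 7 1-[2,4-bis(benzyloxy)-6-hydroxyphenyl]ethan-1-one
Conditions: BnBr (2.1 equiv), K2CO3, DMF, rt
Reagents that add atoms: benzyl bromide, BrCc1ccccc1
Why: Williamson etherification that should stop at the bis-ether because the remaining ortho hydroxyl is hydrogen-bonded to the acetyl carbonyl and is the poorest nucleophile.

Step 5
Reactants: 7 1-[2,4-bis(benzyloxy)-6-hydroxyphenyl]ethan-1-one
Product: 9 1-[2,4-bis(benzyloxy)-6-(tert-butyldimethylsilyloxy)phenyl]-3-(dimethylamino)propan-1-one, via bis-silyl enol ether 8 (not isolated)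
Conditions: TBSOTf (2.3 equiv), Et3N (3 equiv), CH2Cl2, 0 °C to rt; then CH2=NMe2+ I− (Eschenmoser's salt), rt; aq NaHCO3
Reagents that add atoms: tert-butyldimethylsilyl triflate, CC(C)(C)[Si](C)(C)OS(=O)(=O)C(F)(F)F; Eschenmoser's salt (N,N-dimethylmethyleneiminium iodide), C=[N+](C)C.[I-]
Why: The silyl triflate and amine silylate the chelated phenol and turn the methyl ketone into its silyl enol ether without forming a metal enolate that could take over the neighbouring aryl silyl group, and the enol ether then undergoes a Mannich reaction with the preformed iminium salt at its terminal carbon.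

Step 6
Reactants: 9 1-[2,4-bis(benzyloxy)-6-(tert-butyldimethylsilyloxy)phenyl]-3-(dimethylamino)propan-1-one
Product: 11 1-[2,4-bis(benzyloxy)-6-(tert-butyldimethylsilyloxy)phenyl]prop-2-en-1-one, via trimethylammonium iodide 10 (not isolated)
Conditions: MeI, CH2Cl2, rt; then aq NaHCO3, rt
Reagents that add atoms: none
Why: N-Quaternisation turns the amine into a leaving group and mild base then brings about an E1cB β-elimination to the aryl vinyl ketone, which is kept cold and used at once because such ketones polymerise easily.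

Step 7
Reactants: 5 2,4-bis(benzyloxy)-6-{[(1R)-1-[4-(benzyloxy)phenyl]prop-2-en-1-yl]oxy}benzaldehyde, 11 1-[2,4-bis(benzyloxy)-6-(tert-butyldimethylsilyloxy)phenyl]prop-2-en-1-one
Product: 12 2,4-bis(benzyloxy)-6-{[(1R,2E)-1-[4-(benzyloxy)phenyl]-4-[2,4-bis(benzyloxy)-6-(tert-butyldimethylsilyloxy)phenyl]-4-oxobut-2-en-1-yl]oxy}benzaldehyde
Conditions: second-generation Hoveyda–Grubbs catalyst RuCl2(H2IMes)(=CH–C6H4-2-OiPr) (5 mol %), 11 (2.5 equiv), CH2Cl2, 40 °C
Reagents that add atoms: none
Why: Olefin cross metathesis between a hindered allylic ether that does not homodimerise and an electron-poor vinyl ketone used in excess, which should give the conjugated E-enone under thermodynamic control without touching the formyl group, the silyl ether or the C2'' stereocentre.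

Step 8
Reactants: 12 2,4-bis(benzyloxy)-6-{[(1R,2E)-1-[4-(benzyloxy)phenyl]-4-[2,4-bis(benzyloxy)-6-(tert-butyldimethylsilyloxy)phenyl]-4-oxobut-2-en-1-yl]oxy}benzaldehyde
Product: 13 1-[2,4-bis(benzyloxy)-6-(tert-butyldimethylsilyloxy)phenyl]-2-[(2R,3S)-5,7-bis(benzyloxy)-2-[4-(benzyloxy)phenyl]-4-oxochroman-3-yl]ethan-1-one
Conditions: cis-5a,10b-dihydro-2-(pentafluorophenyl)-4H,6H-indeno[2,1-b][1,2,4]triazolo[4,3-d][1,4]oxazinium tetrafluoroborate (20 mol %, matched enantiomer), iPr2NEt (1.0 equiv), toluene, rt
Reagents that add atoms: none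
Why: The carbene freed from the triazolium salt adds to the formyl group, proton transfer gives the Breslow intermediate, and this acyl anion equivalent attacks the enone β-carbon C3'' to form C4''–C3'', after which protonation of the aryl ketone enolate and loss of the carbene release 13. The closest known reaction type is the enantioselective intramolecular Stetter reaction of oxygen-tethered salicylaldehyde enoates and enones to 3-substituted chroman-4-ones, applied here to a substrate that already carries an aryl group on the tether carbon. Ring C of unit 2 closes in the 6-exo-trig mode. C3'' should be set S by the facial preference of the catalyst acting together with the C2'' (R) aryl group, which sits pseudoequatorial in the chair-like transition state and directs the enone arm trans to itself; as an enolisable α-keto methine C3'' also rests in this trans arrangement under the amine. The step needs carbene catalysis to outrun base chemistry, since C2''–H is vinylogously acidic and ring C of the product can reopen by β-elimination of the phenoxide, which is why only a hindered tertiary amine and a weakly basic N-pentafluorophenyl carbene are used. The E geometry from step 7 places the acceptor within reach, and the silyl ether keeps the ketone-side phenol from adding to the enone.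

Step 9
Reactants: 13 1-[2,4-bis(benzyloxy)-6-(tert-butyldimethylsilyloxy)phenyl]-2-[(2R,3S)-5,7-bis(benzyloxy)-2-[4-(benzyloxy)phenyl]-4-oxochroman-3-yl]ethan-1-one, 14 4-methoxybenzaldehyde
Product: 15 (2R,3R)-1-[2,4-bis(benzyloxy)-6-(tert-butyldimethylsilyloxy)phenyl]-2-[(2R,3S)-5,7-bis(benzyloxy)-2-[4-(benzyloxy)phenyl]-4-oxochroman-3-yl]-3-hydroxy-3-(4-methoxyphenyl)propan-1-one
Conditions: diisopinocampheylboron triflate, Ipc2BOTf (1.5 equiv, the enantiomer that furnishes the R carbinol), iPr2NEt (2 equiv), CH2Cl2, −78 to 0 °C; then 14, −78 to −20 °C; pH 7 buffer, MeOH, H2O2, 0 °C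
Reagents that add atoms: none
Why: Boron-mediated aldol addition in which the less hindered C3 methylene (not the C3'' methine) should be enolised to the Z-enolate, the only geometry that avoids the di-ortho-substituted aryl group, and a closed chair transition state then gives the syn aldol, the isopinocampheyl ligands steering the enolate to the Re face of the aldehyde so that the carbinol carbon and C3 both become R, the sense the substrate itself favours when C3''–H eclipses the enolate and the aldehyde approaches anti to the C2'' side.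

Step 10
Reactants: 15 (2R,3R)-1-[2,4-bis(benzyloxy)-6-(tert-butyldimethylsilyloxy)phenyl]-2-[(2R,3S)-5,7-bis(benzyloxy)-2-[4-(benzyloxy)phenyl]-4-oxochroman-3-yl]-3-hydroxy-3-(4-methoxyphenyl)propan-1-one
Product: 16 (2R,3R)-1-[2,4-bis(benzyloxy)-6-hydroxyphenyl]-2-[(2R,3S)-5,7-bis(benzyloxy)-2-[4-(benzyloxy)phenyl]-4-oxochroman-3-yl]-3-hydroxy-3-(4-methoxyphenyl)propan-1-one
Conditions: Bu4NF (1.1 equiv), AcOH (1.1 equiv), THF, 0 °C
Reagents that add atoms: none
Why: Fluoride cleaves the aryl silyl ether, and buffering with acetic acid keeps the medium near neutral so that the β-hydroxy ketone should neither undergo retro-aldol cleavage nor dehydrate, with no acid strong enough to ionise the 4-methoxybenzylic carbinol, which is the reason this phenol is masked as a silyl ether and not as an acetal.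

Step 11
Reactants: 16 (2R,3R)-1-[2,4-bis(benzyloxy)-6-hydroxyphenyl]-2-[(2R,3S)-5,7-bis(benzyloxy)-2-[4-(benzyloxy)phenyl]-4-oxochroman-3-yl]-3-hydroxy-3-(4-methoxyphenyl)propan-1-one
Product: 17 (2S,3R)-5,7-bis(benzyloxy)-3-[(2R,3S)-5,7-bis(benzyloxy)-2-[4-(benzyloxy)phenyl]-4-oxochroman-3-yl]-2-(4-methoxyphenyl)chroman-4-one
Conditions: PPh3, DIAD, THF, 0 °C to rt
Reagents that add atoms: none
Why: Intramolecular Mitsunobu etherification in which the chelated phenol displaces the activated carbinol oxygen in a 6-exo-tet SN2 closure with inversion, turning the R carbinol into C2 (S), and because the aldol was syn this inversion places the anisyl group trans to the C3 substituent, which is also the thermodynamically preferred arrangement of this α-keto methine.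

Step 12
Reactants: 17 (2S,3R)-5,7-bis(benzyloxy)-3-[(2R,3S)-5,7-bis(benzyloxy)-2-[4-(benzyloxy)phenyl]-4-oxochroman-3-yl]-2-(4-methoxyphenyl)chroman-4-one
Product: 18 (2S,3R)-3-[(2R,3S)-5,7-dihydroxy-2-(4-hydroxyphenyl)-4-oxochroman-3-yl]-5,7-dihydroxy-2-(4-methoxyphenyl)chroman-4-one (CNP0196568.3)
Conditions: H2 (1 atm), Pd/C (10 wt % Pd), EtOAc/MeOH, rt
Reagents that add atoms: none
Why: Hydrogenolysis of the five benzyl ethers under neutral conditions, which should leave the aryl methyl ether, both ketones and the four stereocentres untouched if it is stopped at complete debenzylation, before the benzylic C2–O1 and C2''–O1'' bonds are attacked.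

Compound list
1 | 4-(benzyloxy)benzaldehyde | O=Cc1ccc(OCc2ccccc2)cc1 | starting material
2 | (1R)-1-[4-(benzyloxy)phenyl]prop-2-en-1-ol | O[C@H](C=C)c1ccc(OCc2ccccc2)cc1 | intermediate
3 | 2,4,6-trifluorobenzaldehyde | O=Cc1c(F)cc(F)cc1F | starting material
4 | 2,4-bis(benzyloxy)-6-fluorobenzaldehyde | O=Cc1c(F)cc(OCc2ccccc2)cc1OCc1ccccc1 | intermediate
5 | 2,4-bis(benzyloxy)-6-{[(1R)-1-[4-(benzyloxy)phenyl]prop-2-en-1-yl]oxy}benzaldehyde | O=Cc1c(OCc2ccccc2)cc(OCc2ccccc2)cc1O[C@H](C=C)c1ccc(OCc2ccccc2)cc1 | intermediate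
6 | 2',4',6'-trihydroxyacetophenone | CC(=O)c1c(O)cc(O)cc1O | starting material
7 | 1-[2,4-bis(benzyloxy)-6-hydroxyphenyl]ethan-1-one | CC(=O)c1c(O)cc(OCc2ccccc2)cc1OCc1ccccc1 | intermediate
8 | tert-butyl({1-[2,4-bis(benzyloxy)-6-(tert-butyldimethylsilyloxy)phenyl]ethenyl}oxy)dimethylsilane (bis-silyl enol ether) | C=C(O[Si](C)(C)C(C)(C)C)c1c(O[Si](C)(C)C(C)(C)C)cc(OCc2ccccc2)cc1OCc1ccccc1 | intermediate
9 | 1-[2,4-bis(benzyloxy)-6-(tert-butyldimethylsilyloxy)phenyl]-3-(dimethylamino)propan-1-one | CN(C)CCC(=O)c1c(O[Si](C)(C)C(C)(C)C)cc(OCc2ccccc2)cc1OCc1ccccc1 | intermediate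
10 | {3-[2,4-bis(benzyloxy)-6-(tert-butyldimethylsilyloxy)phenyl]-3-oxopropyl}trimethylammonium iodide | C[N+](C)(C)CCC(=O)c1c(O[Si](C)(C)C(C)(C)C)cc(OCc2ccccc2)cc1OCc1ccccc1.[I-] | intermediate
11 | 1-[2,4-bis(benzyloxy)-6-(tert-butyldimethylsilyloxy)phenyl]prop-2-en-1-one | C=CC(=O)c1c(O[Si](C)(C)C(C)(C)C)cc(OCc2ccccc2)cc1OCc1ccccc1 | intermediate
12 | 2,4-bis(benzyloxy)-6-{[(1R,2E)-1-[4-(benzyloxy)phenyl]-4-[2,4-bis(benzyloxy)-6-(tert-butyldimethylsilyloxy)phenyl]-4-oxobut-2-en-1-yl]oxy}benzaldehyde | O=Cc1c(OCc2ccccc2)cc(OCc2ccccc2)cc1O[C@H](/C=C/C(=O)c1c(O[Si](C)(C)C(C)(C)C)cc(OCc2ccccc2)cc1OCc1ccccc1)c1ccc(OCc2ccccc2)cc1 | intermediate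
13 | 1-[2,4-bis(benzyloxy)-6-(tert-butyldimethylsilyloxy)phenyl]-2-[(2R,3S)-5,7-bis(benzyloxy)-2-[4-(benzyloxy)phenyl]-4-oxochroman-3-yl]ethan-1-one | O=C(C[C@@H]1C(=O)c2c(OCc3ccccc3)cc(OCc3ccccc3)cc2O[C@H]1c1ccc(OCc2ccccc2)cc1)c1c(O[Si](C)(C)C(C)(C)C)cc(OCc2ccccc2)cc1OCc1ccccc1 | intermediate
14 | 4-methoxybenzaldehyde | COc1ccc(C=O)cc1 | starting material
15 | (2R,3R)-1-[2,4-bis(benzyloxy)-6-(tert-butyldimethylsilyloxy)phenyl]-2-[(2R,3S)-5,7-bis(benzyloxy)-2-[4-(benzyloxy)phenyl]-4-oxochroman-3-yl]-3-hydroxy-3-(4-methoxyphenyl)propan-1-one | COc1ccc([C@H](O)[C@@H]([C@@H]2C(=O)c3c(OCc4ccccc4)cc(OCc4ccccc4)cc3O[C@H]2c2ccc(OCc3ccccc3)cc2)C(=O)c2c(O[Si](C)(C)C(C)(C)C)cc(OCc3ccccc3)cc2OCc2ccccc2)cc1 | intermediate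
16 | (2R,3R)-1-[2,4-bis(benzyloxy)-6-hydroxyphenyl]-2-[(2R,3S)-5,7-bis(benzyloxy)-2-[4-(benzyloxy)phenyl]-4-oxochroman-3-yl]-3-hydroxy-3-(4-methoxyphenyl)propan-1-one | COc1ccc([C@H](O)[C@@H]([C@@H]2C(=O)c3c(OCc4ccccc4)cc(OCc4ccccc4)cc3O[C@H]2c2ccc(OCc3ccccc3)cc2)C(=O)c2c(O)cc(OCc3ccccc3)cc2OCc2ccccc2)cc1 | intermediate
17 | (2S,3R)-5,7-bis(benzyloxy)-3-[(2R,3S)-5,7-bis(benzyloxy)-2-[4-(benzyloxy)phenyl]-4-oxochroman-3-yl]-2-(4-methoxyphenyl)chroman-4-one | COc1ccc([C@H]2Oc3cc(OCc4ccccc4)cc(OCc4ccccc4)c3C(=O)[C@@H]2[C@@H]2C(=O)c3c(OCc4ccccc4)cc(OCc4ccccc4)cc3O[C@H]2c2ccc(OCc3ccccc3)cc2)cc1 | intermediate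
18 | (2S,3R)-3-[(2R,3S)-5,7-dihydroxy-2-(4-hydroxyphenyl)-4-oxochroman-3-yl]-5,7-dihydroxy-2-(4-methoxyphenyl)chroman-4-one (CNP0196568.3) | COc1ccc([C@H]2Oc3cc(O)cc(O)c3C(=O)[C@@H]2[C@@H]2C(=O)c3c(O)cc(O)cc3O[C@H]2c2ccc(O)cc2)cc1 | target

Total step count: 12. Longest linear sequence: 9 steps (6 → 7 → 9 → 11 → 12 → 13 → 15 → 16 → 17 → 18).

Steps most likely to fail

Step 8. The carbene may add too slowly to the di-ortho-substituted, electron-rich formyl group, so that base-induced loss of configuration at C2'' or migration of the enone double bond takes over. The fallback sets out from 12 and comes back at 13 without the carbene or any base: a radical-chain intramolecular hydroacylation (tert-dodecanethiol 30 mol %, AIBN in portions, chlorobenzene, 80 °C). Hydrogen abstraction from the formyl group gives a nucleophilic acyl radical, which closes 6-exo-trig onto the electron-poor enone, and the α-keto radical takes hydrogen back from the thiol. C3'' is then set trans by the C2'' aryl group alone, and a trace of Et3N would complete the equilibration. No compound outside the list is made (entry F0).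

Step 3. Displacement of the last fluorine on the electron-rich ring may be so slow that the alkoxide instead adds to the formyl group, transfers hydride to it or isomerises. The fallback sets out from 2 and 3 and comes back at 5 by reversing the order of the displacements. The lithium alkoxide of 2 (LiN(SiMe3)2, toluene/THF, −78 °C) meets the far more reactive trifluoro aldehyde 3, where lithium bound to the formyl oxygen should direct attack to an ortho fluorine and give 2-{[(1R)-1-[4-(benzyloxy)phenyl]prop-2-en-1-yl]oxy}-4,6-difluorobenzaldehyde F1. Benzyl alcohol and NaH (2 equiv, THF/DMF, 0 °C to rt) then replace the two remaining fluorines to give 5.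

Step 9. Enolisation may take place on the wrong side of the 1,4-diketone, or the facial control may be too weak to fix the carbinol configuration. The fallback sets out from 13 and comes back at 17, giving up reagent control for thermodynamic control and a separation. Bu4NF/AcOH (THF, 0 °C) frees the phenol to give 1-[2,4-bis(benzyloxy)-6-hydroxyphenyl]-2-[(2R,3S)-5,7-bis(benzyloxy)-2-[4-(benzyloxy)phenyl]-4-oxochroman-3-yl]ethan-1-one F2. Amine-mediated aldol condensation with 14 and oxa-Michael ring closure (pyrrolidine, EtOH, 50 °C) should then give the two trans-configured flavanones, 17 and its unit 1 epimer (2R,3S)-5,7-bis(benzyloxy)-3-[(2R,3S)-5,7-bis(benzyloxy)-2-[4-(benzyloxy)phenyl]-4-oxochroman-3-yl]-2-(4-methoxyphenyl)chroman-4-one F3, which are diastereomers and are separated by chromatography.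

Further compounds
F0 | step 8 | none | none
F1 | step 3 | 2-{[(1R)-1-[4-(benzyloxy)phenyl]prop-2-en-1-yl]oxy}-4,6-difluorobenzaldehyde | O=Cc1c(F)cc(F)cc1O[C@H](C=C)c1ccc(OCc2ccccc2)cc1
F2 | step 9 | 1-[2,4-bis(benzyloxy)-6-hydroxyphenyl]-2-[(2R,3S)-5,7-bis(benzyloxy)-2-[4-(benzyloxy)phenyl]-4-oxochroman-3-yl]ethan-1-one | O=C(C[C@@H]1C(=O)c2c(OCc3ccccc3)cc(OCc3ccccc3)cc2O[C@H]1c1ccc(OCc2ccccc2)cc1)c1c(O)cc(OCc2ccccc2)cc1OCc1ccccc1
F3 | step 9 | (2R,3S)-5,7-bis(benzyloxy)-3-[(2R,3S)-5,7-bis(benzyloxy)-2-[4-(benzyloxy)phenyl]-4-oxochroman-3-yl]-2-(4-methoxyphenyl)chroman-4-one | COc1ccc([C@@H]2Oc3cc(OCc4ccccc4)cc(OCc4ccccc4)c3C(=O)[C@H]2[C@@H]2C(=O)c3c(OCc4ccccc4)cc(OCc4ccccc4)cc3O[C@H]2c2ccc(OCc3ccccc3)cc2)cc1
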